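**Retrosynthetic overview** (ring numbering used throughout: C1(=O), C2(OMe), C3(H), C4(=O), C5(Me), C6(hexaprenyl); "hexaprenyl" = (2E,6E,10E,14E,18E)-3,7,11,15,19,23-hexamethyltetracosa-2,6,10,14,18,22-hexaen-1-yl)
- The O-methyl group and the C1 oxygen are added last (O-methylation of a 2-hydroxyquinone, Teuber oxidation), which leads back to 4-methyl-5-hexaprenylresorcinol.
- Enabling feature: C2 and C4 carry oxygen in a 1,3-relationship and flank C3, the only CH of the ring, so C2–C3–C4 is a masked β-diketone. C1 carries no carbon substituent and lies para to C4, so its oxygen can enter by phenol oxidation.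
- The benzene ring, the only ring, is made in one pot from methyl hexaprenylpropiolate and 3-methylpentane-2,4-dione: Michael addition (C5–C6), ring closure by Claisen condensation (C2–C3), then loss of the spare acetyl group.
- The ynoate comes from all-E-hexaprenyl bromide and methyl propiolate; the C30 chain comes from two farnesyl units by sulfone alkylation and reductive desulfonylation.

Key step: step 8

Remark on the chemistry: all-E-hexaprenol is not taken as purchasable, so the chain is assembled from (2E,6E)-farnesyl bromide and (2E,6E)-farnesyl acetate, both commercial.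

Step 1
Reactants: 1 (2E,6E)-farnesyl bromide
Product: 2 (2E,6E)-farnesyl phenyl sulfone
Conditions: PhSO2Na, DMF, rt
Reagents that add atoms: sodium benzenesulfinate, [Na+].[O-]S(=O)c1ccccc1
Why: SN2 S-alkylation of the sulfinate by the primary allylic bromide should give the sulfone without touching the two E-alkenes.

Step 2
Reactants: 3 (2E,6E)-farnesyl acetate
Product: 4 (2E,6E,10E)-12-hydroxy-3,7,11-trimethyldodeca-2,6,10-trien-1-yl acetate
Conditions: SeO2 (10 mol %), t-BuOOH, salicylic acid (cat.), CH2Cl2, rt
Reagents that add atoms: tert-butyl hydroperoxide, CC(C)(C)OO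
Why: Riley-type allylic oxidation (ene reaction, then [2,3]-sigmatropic shift) should attack the terminal, most electron-rich alkene at its E-methyl group and give the E-allylic alcohol, the alkene next to the acetate being deactivated.

Step 3
Reactants: 4 (2E,6E,10E)-12-hydroxy-3,7,11-trimethyldodeca-2,6,10-trien-1-yl acetate
Product: 5 (2E,6E,10E)-12-bromo-3,7,11-trimethyldodeca-2,6,10-trien-1-yl acetate
Conditions: CBr4, PPh3, CH2Cl2, 0 °C
Reagents that add atoms: carbon tetrabromide, BrC(Br)(Br)Br
Why: The Appel reaction should convert the primary allylic alcohol into the bromide under neutral conditions, without allylic transposition and without loss of the acetate.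

Step 4
Reactants: 2 (2E,6E)-farnesyl phenyl sulfone; 5 (2E,6E,10E)-12-bromo-3,7,11-trimethyldodeca-2,6,10-trien-1-yl acetate
Product: 7 (2E,6E,10E,14E,18E)-3,7,11,15,19,23-hexamethyl-13-(phenylsulfonyl)tetracosa-2,6,10,14,18,22-hexaen-1-yl acetate (racemic at C13), via lithiated sulfone 6 (not isolated)
Conditions: n-BuLi, THF/DMPU, −78 °C; then 5, −78 to −40 °C
Reagents that add atoms: none
Why: Biellmann-type alkylation, in which the sulfone-stabilized allyl anion should react at its α-carbon with the primary allylic bromide faster than with the acetate at −78 °C; the sulfone-bearing stereocentre forms as a racemate and is removed in step 5.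

Step 5
Reactants: 7 (2E,6E,10E,14E,18E)-3,7,11,15,19,23-hexamethyl-13-(phenylsulfonyl)tetracosa-2,6,10,14,18,22-hexaen-1-yl acetate
Product: 9 all-E-hexaprenol, via hydroxy sulfone 8 (not isolated)
Conditions: LiBHEt3 (5 equiv), THF, −78 to 0 °C; then PdCl2(dppp) (5 mol %), 0 °C to rt
Reagents that add atoms: none
Why: The hydride should first cleave the acetate (so no allylic ester is left for the catalyst), after which zerovalent palladium ionizes the allylic sulfone and the π-allyl complex takes hydride at its less substituted terminus (palladium-catalysed reductive desulfonylation), which keeps the trisubstituted E-alkene in place.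

Step 6
Reactants: 9 all-E-hexaprenol
Product: 10 all-E-hexaprenyl bromide
Conditions: PBr3, Et2O, −10 °C
Reagents that add atoms: phosphorus tribromide, BrP(Br)Br
Why: Bromination of the primary allylic alcohol through its phosphite ester at low temperature should proceed by SN2 with the alkene position and geometry retained.

Step 7
Reactants: 10 all-E-hexaprenyl bromide; 11 methyl propiolate
Product: 12 methyl (5E,9E,13E,17E,21E)-6,10,14,18,22,26-hexamethylheptacosa-5,9,13,17,21,25-hexaen-2-ynoate (methyl hexaprenylpropiolate)
Conditions: CuI (10 mol %), NaI (10 mol %), K2CO3, DMF, rt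
Reagents that add atoms: none
Why: Copper-mediated allylation of the terminal alkyne, in which the copper acetylide should substitute the primary allylic bromide at its unsubstituted terminus and give the 1,4-enyne with the E-alkene intact; carbonate is too weak a base to shift the skipped enynoate.

Step 8
Reactants: 12 methyl hexaprenylpropiolate; 13 3-methylpentane-2,4-dione
Product: 16 4-methyl-5-hexaprenylbenzene-1,3-diol, via Michael adduct 14 (not isolated), via acetylcyclohexenedione 15 (not isolated)
Conditions: KOt-Bu (10 mol %), THF, 0 °C to rt; then LiN(SiMe3)2 (2.3 equiv), −78 to 0 °C; then MeOH, rt; aq. NH4Cl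
Reagents that add atoms: none
Why: Proposed new method: the potassium enolate of 13 should add through carbon to the β-carbon of ynoate 12 (Michael addition), and protonation of the allenolate anti to the new quaternary centre places that centre cis to the ester in 14; LiN(SiMe3)2 then enolizes an acetyl methyl group, whose carbon attacks the ester carbonyl in a 6-(enolexo)-exo-trig Claisen (Dieckmann) closure that makes the bond between the future methoxy-bearing carbon C2 and the ring CH C3 and gives 15. The methoxide expelled in that closure cleaves the remaining acetyl group by retro-Claisen fragmentation, and aromatization to the resorcinolate makes this last event irreversible. The closest known reaction type is the Michael–Claisen annulation of 1,3-dicarbonyl donors with conjugated acceptors, which gives dihydroresorcinols from enones and resorcinols from acetylenic acceptors; new here is the tertiary diketone donor, whose second acetyl group serves as a traceless activating group. The ring closes in this single mode and no stereocentre survives, because the quaternary carbon of 15 becomes an aromatic carbon. The step needs carbon- over oxygen-attack of the enolate, the cis geometry of 14, and enolization at the acetyl group and not at the doubly allylic chain methylene: the first is the thermodynamic outcome of a reversible addition, the second follows from anti protonation, and the third from the position of that methylene trans to the ester, out of reach of the syn-directed γ-deprotonation by a lithium amide. Regiochemistry is fixed by construction, since the symmetric donor can bond only through its methyl-bearing carbon and the ester carbon can only become the oxygenated carbon flanked by two CH groups, which puts the chain meta to both oxygens.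

Step 9
Reactants: 16 4-methyl-5-hexaprenylbenzene-1,3-diol
Product: 17 2-hydroxy-5-methyl-6-hexaprenyl-1,4-benzoquinone
Conditions: (KSO3)2NO (2.5 equiv), KH2PO4, Bu4NHSO4 (cat.), CH2Cl2/H2O, rt
Reagents that add atoms: potassium nitrosodisulfonate (Fremy's salt), [K+].[K+].[O]N(S(=O)(=O)[O-])S(=O)(=O)[O-]
Why: Teuber oxidation, in which the nitroxyl radical should deliver oxygen to C1, the free position para to the C4 hydroxyl and ortho to the C2 hydroxyl, so that either phenoxyl radical leads to the same 2-hydroxy-1,4-quinone, while the isolated chain alkenes are inert to the reagent.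

Step 10
Reactants: 17 2-hydroxy-5-methyl-6-hexaprenyl-1,4-benzoquinone
Product: 18 2-methoxy-5-methyl-6-hexaprenyl-1,4-benzoquinone (5-demethoxyubiquinone-6, the target)
Conditions: MeI, Ag2O, CH2Cl2, rt, dark
Reagents that add atoms: iodomethane, CI
Why: Silver-assisted O-methylation of the acidic vinylogous acid (Williamson-type etherification) should give the 2-methoxy-1,4-quinone and not the less stable ortho-quinone ether, under neutral conditions that spare the polyene.

**Compound list**
1 | (2E,6E)-farnesyl bromide | BrC/C=C(\C)CC/C=C(\C)CCC=C(C)C | starting material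
2 | (2E,6E)-farnesyl phenyl sulfone | O=S(=O)(C/C=C(\C)CC/C=C(\C)CCC=C(C)C)c1ccccc1 | intermediate
3 | (2E,6E)-farnesyl acetate | CC(=O)OC/C=C(\C)CC/C=C(\C)CCC=C(C)C | starting material
4 | (2E,6E,10E)-12-hydroxy-3,7,11-trimethyldodeca-2,6,10-trien-1-yl acetate | CC(=O)OC/C=C(\C)CC/C=C(\C)CC/C=C(\C)CO | intermediate
5 | (2E,6E,10E)-12-bromo-3,7,11-trimethyldodeca-2,6,10-trien-1-yl acetate | CC(=O)OC/C=C(\C)CC/C=C(\C)CC/C=C(\C)CBr | intermediate
6 | α-lithio-(2E,6E)-farnesyl phenyl sulfone | [Li]C(/C=C(\C)CC/C=C(\C)CCC=C(C)C)S(=O)(=O)c1ccccc1 | intermediate (not isolated)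
7 | (2E,6E,10E,14E,18E)-3,7,11,15,19,23-hexamethyl-13-(phenylsulfonyl)tetracosa-2,6,10,14,18,22-hexaen-1-yl acetate, racemic at C13 | CC(=O)OC/C=C(\C)CC/C=C(\C)CC/C=C(\C)CC(/C=C(\C)CC/C=C(\C)CCC=C(C)C)S(=O)(=O)c1ccccc1 | intermediate
8 | (2E,6E,10E,14E,18E)-3,7,11,15,19,23-hexamethyl-13-(phenylsulfonyl)tetracosa-2,6,10,14,18,22-hexaen-1-ol, racemic at C13 | OC/C=C(\C)CC/C=C(\C)CC/C=C(\C)CC(/C=C(\C)CC/C=C(\C)CCC=C(C)C)S(=O)(=O)c1ccccc1 | intermediate (not isolated)
9 | all-E-hexaprenol, (2E,6E,10E,14E,18E)-3,7,11,15,19,23-hexamethyltetracosa-2,6,10,14,18,22-hexaen-1-ol | OC/C=C(\C)CC/C=C(\C)CC/C=C(\C)CC/C=C(\C)CC/C=C(\C)CCC=C(C)C | intermediate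
10 | all-E-hexaprenyl bromide | BrC/C=C(\C)CC/C=C(\C)CC/C=C(\C)CC/C=C(\C)CC/C=C(\C)CCC=C(C)C | intermediate
11 | methyl propiolate | C#CC(=O)OC | starting material
12 | methyl (5E,9E,13E,17E,21E)-6,10,14,18,22,26-hexamethylheptacosa-5,9,13,17,21,25-hexaen-2-ynoate | COC(=O)C#CC/C=C(\C)CC/C=C(\C)CC/C=C(\C)CC/C=C(\C)CC/C=C(\C)CCC=C(C)C | intermediate
13 | 3-methylpentane-2,4-dione | CC(=O)C(C)C(C)=O | starting material
14 | methyl (2Z,5E,9E,13E,17E,21E)-6,10,14,18,22,26-hexamethyl-3-(3-methyl-2,4-dioxopentan-3-yl)heptacosa-2,5,9,13,17,21,25-heptaenoate | COC(=O)/C=C(\C(C)(C(C)=O)C(C)=O)C/C=C(\C)CC/C=C(\C)CC/C=C(\C)CC/C=C(\C)CC/C=C(\C)CCC=C(C)C | intermediate (not isolated)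
15 | 4-acetyl-4-methyl-5-hexaprenylcyclohex-5-ene-1,3-dione, racemic | CC(=O)C1(C)C(=O)CC(=O)C=C1C/C=C(\C)CC/C=C(\C)CC/C=C(\C)CC/C=C(\C)CC/C=C(\C)CCC=C(C)C | intermediate (not isolated)
16 | 4-methyl-5-hexaprenylbenzene-1,3-diol | Cc1c(O)cc(O)cc1C/C=C(\C)CC/C=C(\C)CC/C=C(\C)CC/C=C(\C)CC/C=C(\C)CCC=C(C)C | intermediate
17 | 2-hydroxy-5-methyl-6-hexaprenyl-1,4-benzoquinone | OC1=CC(=O)C(C)=C(C/C=C(\C)CC/C=C(\C)CC/C=C(\C)CC/C=C(\C)CC/C=C(\C)CCC=C(C)C)C1=O | intermediate
18 | 2-methoxy-5-methyl-6-hexaprenyl-1,4-benzoquinone | COC1=CC(=O)C(C)=C(C/C=C(\C)CC/C=C(\C)CC/C=C(\C)CC/C=C(\C)CC/C=C(\C)CCC=C(C)C)C1=O | target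

**Step count**
Total steps: 10. Longest linear sequence: 9 steps (from 3 to 18, steps 2 to 10).

**Steps most likely to fail**

1. Step 8 (Proposed new method). The hindered tertiary enolate may add to the β-alkyl ynoate too slowly, so that oxygen-attack or a base-induced prototropic shift of the skipped enynoate to an allenoate takes over; that shift would also scramble the first chain alkene. An adduct formed with the quaternary carbon trans to the ester cannot cyclize. The fallback sets out from 10 and comes back at 18, so it also replaces steps 9 and 10. Bromide 10 would be treated with Bu3SnLi in THF at −78 °C to give tributyl(hexaprenyl)stannane F1. F1 would be added to purchased 2-methoxy-5-methyl-1,4-benzoquinone with BF3·OEt2 in CH2Cl2 at −78 °C (Lewis acid-mediated allylstannane addition to the cross-conjugated C1 carbonyl, then allyl shift to the free neighbouring carbon C6), which should give 2-methoxy-5-methyl-6-hexaprenylhydroquinone F2 with the E-geometry retained. Oxidation of F2 with Ag2O in Et2O would give 18.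

2. Step 7. Attack of the acetylide at the substituted terminus of the allyl system (allylic transposition) and prototropic isomerization of the doubly activated methylene in the product may erode the yield and the E-geometry. The fallback sets out from 10 and comes back at 12. Bromide 10 would be coupled with HC≡CMgBr and CuCl (cat.) in THF to give the base-stable terminal enyne, hexaprenylacetylene F3. Deprotonation of F3 with n-BuLi at −78 °C and trapping with methyl chloroformate would give 12, so the ester is introduced under kinetic conditions only.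

3. Step 9. Radical attack at C3, between the two hydroxyls, and slow conversion of the very lipophilic substrate in the two-phase medium may lower the yield of the para-quinone. The fallback sets out from 16 and comes back at 18. A Mitsunobu etherification of 16 (MeOH, PPh3, DIAD, THF) should methylate the less hindered hydroxyl, the one not next to the ring methyl, and give 5-methoxy-2-methyl-3-hexaprenylphenol F4. Aerobic oxidation of this monophenol at its free para position with Co(salen) (a divalent cobalt complex) and O2 in DMF would give 18 directly.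

**Further compounds**
F1 | step 8 | tributyl(hexaprenyl)stannane | CCCC[Sn](CCCC)(CCCC)C/C=C(\C)CC/C=C(\C)CC/C=C(\C)CC/C=C(\C)CC/C=C(\C)CCC=C(C)C
F2 | step 8 | 2-methoxy-5-methyl-6-hexaprenylbenzene-1,4-diol | COc1cc(O)c(C)c(C/C=C(\C)CC/C=C(\C)CC/C=C(\C)CC/C=C(\C)CC/C=C(\C)CCC=C(C)C)c1O
F3 | step 7 | hexaprenylacetylene, (5E,9E,13E,17E,21E)-6,10,14,18,22,26-hexamethylheptacosa-5,9,13,17,21,25-hexaen-1-yne | C#CC/C=C(\C)CC/C=C(\C)CC/C=C(\C)CC/C=C(\C)CC/C=C(\C)CCC=C(C)C
F4 | step 9 | 5-methoxy-2-methyl-3-hexaprenylphenol | COc1cc(O)c(C)c(C/C=C(\C)CC/C=C(\C)CC/C=C(\C)CC/C=C(\C)CC/C=C(\C)CCC=C(C)C)c1
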